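**Strategy.** The pyran ring C (O1–C2–C3–C4–C4a–C8a) is cut across C4–C3 and O1–C2. It is read as the oxa-[4+2] adduct of a ring-A ortho-quinone methide (O1=C8a–C4a=C4, with the acylphloroglucinol ring on C4) and a para-oxygenated styrene (C2=C3). The feature exploited is the doubly benzylic C4 next to a phenolic O1 on ring A, cis-1,3 to the C2 aryl group. A chiral Brønsted acid dehydrates a racemic 2-hydroxybenzhydrol that lacks the pyran ring and steers the endo cycloaddition. This closes the last ring, forms two bonds and sets C2 and C4 in one operation. All other oxygens are benzyl ethers, removed together at the end.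

Key step: step 4

Remark on the chemistry: the target is read as the 2,4-cis flavan with (2R,4R) configuration. 1,3,5-Tris(benzyloxy)benzene, 9-phenylnonanoic acid, 3-(benzyloxy)phenol and 4-(benzyloxy)styrene are assumed to be catalogue compounds.

**Step 1**
Reactants: 1 1,3,5-tris(benzyloxy)benzene; 2 9-phenylnonanoic acid
Product: 4 1-[2,4,6-tris(benzyloxy)phenyl]-9-phenylnonan-1-one, via 9-phenylnonanoic trifluoroacetic anhydride 3 (not isolated)
Conditions: 2, TFAA (1.1 equiv), CH2Cl2, 0 °C; then 1, 0 °C to rt
Reagents that add atoms: none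
Why: Friedel–Crafts acylation by the preformed mixed trifluoroacetic anhydride; the three ring positions of the triply activated arene are equivalent, the first ketone shields and deactivates the ring against a second acylation, and the metal-free, weakly acidic medium should leave the benzyl ethers intact.

**Step 2**
Reactants: 4 1-[2,4,6-tris(benzyloxy)phenyl]-9-phenylnonan-1-one
Product: 6 2,4,6-tris(benzyloxy)-3-(9-phenylnonanoyl)benzaldehyde, via aryl iminium chloride 5 (not isolated)
Conditions: POCl3, DMF, 0 °C to rt; then ice/H2O, rt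
Reagents that add atoms: DMF (CN(C)C=O); water (O)
Why: Vilsmeier–Haack formylation; the two equivalent free ring positions are ortho/para to three benzyloxy groups and only meta to the twisted ketone, so the chloroiminium ion should attack the ring well below the temperature at which the hindered ketone would enolise, and hydrolysis of the aryl iminium salt gives the aldehyde.

**Step 3**
Reactants: 6 2,4,6-tris(benzyloxy)-3-(9-phenylnonanoyl)benzaldehyde; 7 3-(benzyloxy)phenol
Product: 9 rac-1-{2,4,6-tris(benzyloxy)-3-[(4-(benzyloxy)-2-hydroxyphenyl)(hydroxy)methyl]phenyl}-9-phenylnonan-1-one, via bromomagnesium 3-(benzyloxy)phenoxide 8 (not isolated)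
Conditions: 7, EtMgBr (1.0 equiv), Et2O, 0 °C; solvent exchange to toluene; then 6, rt; pH 7 aqueous work-up
Reagents that add atoms: none
Why: Magnesium-templated ortho-specific hydroxyalkylation of a bromomagnesium phenoxide; magnesium binds the aldehyde (far more electrophilic than the di-ortho-substituted ketone) and delivers it to C6 of the phenoxide, the ortho carbon para to the benzyloxy group, while the other ortho site lies between two oxygens; the carbinol centre is racemic and is erased in step 4.

**Step 4**
Reactants: 9 rac-1-{2,4,6-tris(benzyloxy)-3-[(4-(benzyloxy)-2-hydroxyphenyl)(hydroxy)methyl]phenyl}-9-phenylnonan-1-one; 10 4-(benzyloxy)styrene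
Product: 12 1-{2,4,6-tris(benzyloxy)-3-[(2R,4R)-7-(benzyloxy)-2-[4-(benzyloxy)phenyl]-3,4-dihydro-2H-chromen-4-yl]phenyl}-9-phenylnonan-1-one, via ortho-quinone methide 11 (not isolated)
Conditions: (R)-3,3'-bis(2,4,6-triisopropylphenyl)-1,1'-binaphthyl-2,2'-diyl N-(trifluoromethylsulfonyl)phosphoramide (10 mol%), 10 (3 equiv), toluene, 5 Å molecular sieves, −20 °C to rt
Reagents that add atoms: none
Why: The acid ionises the benzylic hydroxyl of 9 and water is lost to give the E-configured quinone methide 11, held by hydrogen bonding and ion pairing to the chiral phosphoramide, whereupon the CH2 terminus of 10 bonds to the exocyclic carbon (C4) while the quinone methide oxygen (O1) closes on the benzylic carbon (C2) in a concerted but asynchronous inverse-electron-demand oxa-Diels–Alder reaction. The closest known reaction type is the chiral Brønsted acid-catalysed [4+2] cycloaddition of ortho-quinone methides generated from 2-hydroxybenzhydrols with styrenes, which gives cis-2,4-diarylchromans. The pyran ring is closed by intermolecular [4+2] annulation, four ring atoms (O1, C8a, C4a, C4) coming from the heterodiene and two (C3, C2) from the alkene. C4 is set by the catalyst, which blocks one face of the planar quinone methide, and C2 is set relative to C4 by the endo placement of the styrene aryl group under the heterodiene, which turns the E geometry into the 2,4-cis relation; the (R)-catalyst is proposed for the (2R,4R) series and its mirror image is taken if the sense of induction proves opposite. The step needs a single site of quinone methide formation and a single orientation of the alkene: the three benzyl ethers on the acylphloroglucinol ring leave the ring A phenol as the only oxygen that can become O1, and the polarity match (electrophilic C4, cation-stabilising 4-benzyloxyphenyl group at C2) fixes the regiochemistry. An excess of 10 at low temperature should keep acid-induced oligomerisation of the styrene in check.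

**Step 5**
Reactants: 12 1-{2,4,6-tris(benzyloxy)-3-[(2R,4R)-7-(benzyloxy)-2-[4-(benzyloxy)phenyl]-3,4-dihydro-2H-chromen-4-yl]phenyl}-9-phenylnonan-1-one
Product: 13 1-{2,4,6-trihydroxy-3-[(2R,4R)-7-hydroxy-2-(4-hydroxyphenyl)-3,4-dihydro-2H-chromen-4-yl]phenyl}-9-phenylnonan-1-one
Conditions: H2 (1 atm), Pd(OH)2/C, EtOAc/MeOH, rt
Reagents that add atoms: none
Why: Heterogeneous hydrogenolysis of the five aryl benzyl ethers; the cyclic C2–O1 ether of a flavan and a hindered aryl ketone that becomes chelated by its ortho hydroxyls are expected to resist these mild neutral conditions, under which neither C2 nor C4 can epimerise.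

**Compound list**
1 | 1,3,5-tris(benzyloxy)benzene | C(Oc1cc(OCc2ccccc2)cc(OCc2ccccc2)c1)c1ccccc1 | starting material
2 | 9-phenylnonanoic acid | OC(=O)CCCCCCCCc1ccccc1 | starting material
3 | 9-phenylnonanoic trifluoroacetic anhydride (formed in the flask) | O=C(CCCCCCCCc1ccccc1)OC(=O)C(F)(F)F | intermediate
4 | 1-[2,4,6-tris(benzyloxy)phenyl]-9-phenylnonan-1-one | O=C(CCCCCCCCc1ccccc1)c1c(OCc2ccccc2)cc(OCc2ccccc2)cc1OCc1ccccc1 | intermediate
5 | N-{[2,4,6-tris(benzyloxy)-3-(9-phenylnonanoyl)phenyl]methylidene}-N-methylmethanaminium chloride (formed in the flask) | C[N+](C)=Cc1c(OCc2ccccc2)cc(OCc2ccccc2)c(C(=O)CCCCCCCCc2ccccc2)c1OCc1ccccc1.[Cl-] | intermediate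
6 | 2,4,6-tris(benzyloxy)-3-(9-phenylnonanoyl)benzaldehyde | O=Cc1c(OCc2ccccc2)cc(OCc2ccccc2)c(C(=O)CCCCCCCCc2ccccc2)c1OCc1ccccc1 | intermediate
7 | 3-(benzyloxy)phenol | Oc1cccc(OCc2ccccc2)c1 | starting material
8 | bromomagnesium 3-(benzyloxy)phenoxide (formed in the flask) | Br[Mg]Oc1cccc(OCc2ccccc2)c1 | intermediate
9 | rac-1-{2,4,6-tris(benzyloxy)-3-[(4-(benzyloxy)-2-hydroxyphenyl)(hydroxy)methyl]phenyl}-9-phenylnonan-1-one | O=C(CCCCCCCCc1ccccc1)c1c(OCc2ccccc2)cc(OCc2ccccc2)c(C(O)c2ccc(OCc3ccccc3)cc2O)c1OCc1ccccc1 | intermediate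
10 | 4-(benzyloxy)styrene | C=Cc1ccc(OCc2ccccc2)cc1 | starting material
11 | (E)-3-(benzyloxy)-6-{[2,4,6-tris(benzyloxy)-3-(9-phenylnonanoyl)phenyl]methylidene}cyclohexa-2,4-dien-1-one (ortho-quinone methide, formed in the flask) | O=C1C=C(OCc2ccccc2)C=C/C1=C\c1c(OCc2ccccc2)cc(OCc2ccccc2)c(C(=O)CCCCCCCCc2ccccc2)c1OCc1ccccc1 | intermediate
12 | 1-{2,4,6-tris(benzyloxy)-3-[(2R,4R)-7-(benzyloxy)-2-[4-(benzyloxy)phenyl]-3,4-dihydro-2H-chromen-4-yl]phenyl}-9-phenylnonan-1-one (2,4-cis) | O=C(CCCCCCCCc1ccccc1)c1c(OCc2ccccc2)cc(OCc2ccccc2)c([C@@H]2C[C@H](c3ccc(OCc4ccccc4)cc3)Oc3cc(OCc4ccccc4)ccc32)c1OCc1ccccc1 | intermediate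
13 | 1-{2,4,6-trihydroxy-3-[(2R,4R)-7-hydroxy-2-(4-hydroxyphenyl)-3,4-dihydro-2H-chromen-4-yl]phenyl}-9-phenylnonan-1-one (2,4-cis) | O=C(CCCCCCCCc1ccccc1)c1c(O)cc(O)c([C@@H]2C[C@H](c3ccc(O)cc3)Oc3cc(O)ccc32)c1O | target

**Total step count:** 5. **Longest linear sequence:** 5 steps (1 → 4 → 6 → 9 → 12 → 13).

**Steps most likely to fail**

Step 4 (key step). What may go wrong is poor facial discrimination at the hindered quinone methide, acid-initiated oligomerisation of the electron-rich styrene, or acid-mediated ionisation of the product at C2 that erodes the cis relation. The fallback sets out from 9 and comes back at 13; it still closes the pyran ring last but sets C2 afterwards. 4-(Benzyloxy)benzonitrile and MeMgBr in THF should give bromomagnesium 1-[4-(benzyloxy)phenyl]ethan-1-iminide F1, which is acetylated in the same flask with Ac2O to N-{1-[4-(benzyloxy)phenyl]ethenyl}acetamide F2. With 3,3'-bis(2,4,6-triisopropylphenyl)-1,1'-binaphthyl-2,2'-diyl hydrogen phosphate (enantiomer chosen for the 4R adduct) in CH2Cl2, 9 is dehydrated to 11, and the far more nucleophilic enamide adds and cyclises (known enamide/ortho-quinone methide [4+2], with the N–H and the quinone methide oxygen both bound to the catalyst). This should give N-[(4R)-7-(benzyloxy)-2-[4-(benzyloxy)phenyl]-4-[2,4,6-tris(benzyloxy)-3-(9-phenylnonanoyl)phenyl]-3,4-dihydro-2H-chromen-2-yl]acetamide F3, in which the configuration at C2 is of no consequence. TsOH in toluene then expels acetamide to give 1-{2,4,6-tris(benzyloxy)-3-[(4R)-7-(benzyloxy)-2-[4-(benzyloxy)phenyl]-4H-chromen-4-yl]phenyl}-9-phenylnonan-1-one F4. H2 over Pd/C should saturate the enol ether from the face opposite the C4 aryl group (giving the cis flavan) and remove the five benzyl groups, giving 13 directly.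

Step 3. What may go wrong is ionisation of the magnesium alkoxide of the product to the quinone methide and its capture by a second phenoxide, or sluggish addition to the di-ortho-substituted aldehyde. The fallback sets out from 6 and 7 and comes back at 9. Heating both with PhB(OH)2 and catalytic propionic acid in toluene with azeotropic removal of water (boron-templated ortho-hydroxyalkylation) should give the cyclic boronate 1-{2,4,6-tris(benzyloxy)-3-[7-(benzyloxy)-2-phenyl-4H-1,3,2-benzodioxaborinin-4-yl]phenyl}-9-phenylnonan-1-one F5, which masks the carbinol against ionisation as it forms. Transesterification with propane-1,3-diol at rt then releases 9.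

Step 2. What may go wrong is enolisation and chloroformylation of the ketone in competition with ring formylation, or loss of a benzyl group from an ortho oxygen. The fallback sets out from 2 and comes back at 6; it bypasses step 1 as well and moves the protection to the end. Acid 2 and phloroglucinol (benzene-1,3,5-triol) in BF3·OEt2 at 80 °C should give 1-(2,4,6-trihydroxyphenyl)-9-phenylnonan-1-one F6 (Friedel–Crafts acylation). POCl3/DMF in EtOAc at rt followed by aqueous hydrolysis should give 2,4,6-trihydroxy-3-(9-phenylnonanoyl)benzaldehyde F7 (Vilsmeier–Haack formylation of a free acylphloroglucinol, where the chelated ketone does not compete). BnBr, K2CO3, DMF at 60 °C then gives 6.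

**Further compounds**
F1 | step 4 | bromomagnesium 1-[4-(benzyloxy)phenyl]ethan-1-iminide | CC(=N[Mg]Br)c1ccc(OCc2ccccc2)cc1
F2 | step 4 | N-{1-[4-(benzyloxy)phenyl]ethenyl}acetamide | CC(=O)NC(=C)c1ccc(OCc2ccccc2)cc1
F3 | step 4 | N-[(4R)-7-(benzyloxy)-2-[4-(benzyloxy)phenyl]-4-[2,4,6-tris(benzyloxy)-3-(9-phenylnonanoyl)phenyl]-3,4-dihydro-2H-chromen-2-yl]acetamide (C2 not defined) | O=C(CCCCCCCCc1ccccc1)c1c(OCc2ccccc2)cc(OCc2ccccc2)c([C@@H]2CC(NC(C)=O)(c3ccc(OCc4ccccc4)cc3)Oc3cc(OCc4ccccc4)ccc32)c1OCc1ccccc1
F4 | step 4 | 1-{2,4,6-tris(benzyloxy)-3-[(4R)-7-(benzyloxy)-2-[4-(benzyloxy)phenyl]-4H-chromen-4-yl]phenyl}-9-phenylnonan-1-one | O=C(CCCCCCCCc1ccccc1)c1c(OCc2ccccc2)cc(OCc2ccccc2)c([C@@H]2C=C(c3ccc(OCc4ccccc4)cc3)Oc3cc(OCc4ccccc4)ccc32)c1OCc1ccccc1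
F5 | step 3 | 1-{2,4,6-tris(benzyloxy)-3-[7-(benzyloxy)-2-phenyl-4H-1,3,2-benzodioxaborinin-4-yl]phenyl}-9-phenylnonan-1-one (racemic) | O=C(CCCCCCCCc1ccccc1)c1c(OCc2ccccc2)cc(OCc2ccccc2)c(C2OB(c3ccccc3)Oc3cc(OCc4ccccc4)ccc32)c1OCc1ccccc1
F6 | step 2 | 1-(2,4,6-trihydroxyphenyl)-9-phenylnonan-1-one | O=C(CCCCCCCCc1ccccc1)c1c(O)cc(O)cc1O
F7 | step 2 | 2,4,6-trihydroxy-3-(9-phenylnonanoyl)benzaldehyde | O=Cc1c(O)cc(O)c(C(=O)CCCCCCCCc2ccccc2)c1O
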